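**Retrosynthetic overview**
1. The target, 15-acetoxylabda-8,13E-dien-19-oic acid, is cut at C11–C12: a C11 allylic bromide of the bicyclic core is joined to the α-sulfonyl carbanion of a C12–C16 allyl sulfone, followed by desulfonylation, desilylation and acetylation.
2. C4 (4α-methyl, 4β-carboxyl) comes from a C4 gem-diester: one ester is removed, then the C4 ester enolate is methylated on the α face, away from the axial C10 methyl.
3. The C8=C9 alkene and C11 come from a C9 formyl group (hydrogenation of C6=C7, selenoxide elimination, reduction).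
4. The strategy rests on the trans-fused decalin whose quaternary C10 carries the angular methyl next to C5–H. Ring B (C5–C10) and ring A (C1–C5, C10) are closed together by one intramolecular Diels–Alder reaction that forms C5–C10 and C8–C9 between a C5–C8 E,E-diene and the E-configured C10=C9 enal (formyl carbon = C11), tethered through C1–C3 and a C4 malonate that keeps C4 non-stereogenic.
5. The trienal is assembled from dimethyl malonate, (E)-pent-2-enal (Knoevenagel, deconjugative alkylation) and a C6 iodide cut out of geranyl acetate, which supplies the E alkene of the enal.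

Key step: step 9

Convention: labdane numbering throughout (ring A = C1–C5, C10; ring B = C5–C10; C11 on C9; C17 = methyl on C8; C18/C19 = α/β substituent on C4; C20 = methyl on C10; β = the face of the C10 methyl).
Assumption: the facial sense of step 9 is assigned with the formyl C–H···O pre-transition-state model of oxazaborolidinium ions, in which the (R)-catalyst exposes the Si face of C9; should the adduct prove to be the antipode, the (S)-catalyst is used and nothing else changes.

**Route**

Step 1
Reactants: 1 dimethyl malonate; 2 (E)-pent-2-enal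
Product: 3 dimethyl 2-[(E)-pent-2-enylidene]malonate
Conditions: TiCl4, pyridine, THF, 0 °C → rt
Reagents that add atoms: none
Why: Knoevenagel condensation under TiCl4/pyridine, which dehydrates the titanium aldolate irreversibly and leaves the E alkene of the enal untouched.

Step 2
Reactants: 4 geranyl acetate
Product: 5 6,7-epoxygeranyl acetate (racemic)
Conditions: mCPBA, NaHCO3, CH2Cl2, 0 °C
Reagents that add atoms: 3-chloroperoxybenzoic acid, O=C(OO)c1cccc(Cl)c1
Why: Prilezhaev epoxidation, selective for the electron-rich 6,7-alkene because the 2,3-alkene is deactivated by the allylic acetate; the epoxide stereocentre is cleaved away in step 3.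

Step 3
Reactants: 5 6,7-epoxygeranyl acetate
Product: 6 (E)-3-methyl-6-oxohex-2-enyl acetate
Conditions: H5IO6, THF/H2O, 0 °C
Reagents that add atoms: none
Why: periodic acid opens the epoxide and cleaves the resulting glycol in the same flask (glycol cleavage), leaving the E trisubstituted alkene and the acetate intact.

Step 4
Reactants: 6 (E)-3-methyl-6-oxohex-2-enyl acetate
Product: 7 (E)-6-hydroxy-3-methylhex-2-enyl acetate
Conditions: NaBH4, EtOH, 0 °C
Reagents that add atoms: none
Why: chemoselective borohydride reduction of the aldehyde, the acetate being inert in a short reaction at 0 °C.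

Step 5
Reactants: 7 (E)-6-hydroxy-3-methylhex-2-enyl acetate
Product: 8 (E)-6-iodo-3-methylhex-2-enyl acetate
Conditions: I2, PPh3, imidazole, CH2Cl2, 0 °C → rt
Reagents that add atoms: iodine, II
Why: Appel-type iodination of the primary alcohol by SN2 displacement of the oxyphosphonium group under neutral conditions that spare the allylic acetate.

Step 6
Reactants: 3 dimethyl 2-[(E)-pent-2-enylidene]malonate; 8 (E)-6-iodo-3-methylhex-2-enyl acetate
Product: 10 dimethyl 2-[(E)-6-acetoxy-4-methylhex-4-enyl]-2-[(1E,3E)-penta-1,3-dienyl]malonate, via sodium trienolate 9 (not isolated)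
Conditions: NaH (1.0 equiv), THF/DMF, 0 °C; then 8, 0 °C → rt
Reagents that add atoms: none
Why: deconjugative α-alkylation of an alkylidenemalonate, in which NaH removes the ε-proton and the extended trienolate is alkylated by the primary iodide at the malonate carbon, where the charge density is highest, creating the quaternary C4 and the conjugated C5–C8 diene, expected as the E,E isomer from the extended anion.

Step 7
Reactants: 10 dimethyl 2-[(E)-6-acetoxy-4-methylhex-4-enyl]-2-[(1E,3E)-penta-1,3-dienyl]malonate
Product: 11 dimethyl 2-[(E)-6-hydroxy-4-methylhex-4-enyl]-2-[(1E,3E)-penta-1,3-dienyl]malonate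
Conditions: K2CO3 (cat.), MeOH, 0 °C → rt
Reagents that add atoms: none
Why: base-catalysed transesterification removes the acetate, while the quaternary malonate is already a methyl ester and is unchanged in methanol.

Step 8
Reactants: 11 dimethyl 2-[(E)-6-hydroxy-4-methylhex-4-enyl]-2-[(1E,3E)-penta-1,3-dienyl]malonate
Product: 12 dimethyl 2-[(E)-4-methyl-6-oxohex-4-enyl]-2-[(1E,3E)-penta-1,3-dienyl]malonate
Conditions: MnO2, CH2Cl2, rt
Reagents that add atoms: none
Why: MnO2 oxidises only the allylic alcohol and stops at the aldehyde, keeping the E geometry of the C10=C9 enal on which the trans ring fusion depends.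

Step 9
Reactants: 12 dimethyl 2-[(E)-4-methyl-6-oxohex-4-enyl]-2-[(1E,3E)-penta-1,3-dienyl]malonate
Product: 13 dimethyl 11-oxo-12,13,14,15,16-pentanorlabd-6-ene-18,19-dioate (5α-H, 8β-methyl, 9β-formyl, 10β-methyl)
Conditions: (R)-1-(2-methylphenyl)-3,3-diphenyltetrahydro-1H,3H-pyrrolo[1,2-c][1,3,2]oxazaborole (20 mol%), Tf2NH (18 mol%), CH2Cl2 (0.02 M), −78 → −20 °C
Reagents that add atoms: none
Why: The boron of the N-protonated oxazaborolidinium triflimide binds the formyl oxygen of the s-trans enal and lowers its LUMO, so a concerted but asynchronous [4+2] cycloaddition takes place with the C5–C10 bond the more advanced, as in the known oxazaborolidinium-catalysed intramolecular Diels–Alder reactions of deca-2,7,9-trienals. Ring B closes as the six-membered cycloadduct ring (bonds C5–C10 and C8–C9) and ring A closes in the same event as the six-membered tether ring (C1–C4 chain, fused type 1 mode), helped by the Thorpe–Ingold effect of the C4 gem-diester. The E enal fixes the C9/C10 relation (formyl cis to the C10 methyl), the E,E diene fixes C8, and the formyl-endo transition state, with the C1–C3 tether anti to the diene, fixes C5 against C10 as the trans ring fusion (5α-H, 10β-methyl). The absolute sense comes from the catalyst: the enal stacks on a phenyl ring of the diphenylmethyl unit, which blocks the Re face of C9, so the diene adds to the Si face. The step needs endo selectivity and facial selectivity only at C5 and C10, since C8 and C9 are flattened later; the geometrically pure E enal from geraniol and the Lewis-acid preference for the formyl-endo mode secure the first, the catalyst the second.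

Step 10
Reactants: 13 dimethyl 11-oxo-12,13,14,15,16-pentanorlabd-6-ene-18,19-dioate
Product: 14 dimethyl 11-oxo-12,13,14,15,16-pentanorlabdane-18,19-dioate (8β-methyl, 9β-formyl)
Conditions: H2 (1 atm), Pd/C (10%), EtOAc, rt
Reagents that add atoms: none
Why: heterogeneous hydrogenation of the only alkene, the unhindered cis-disubstituted C6=C7 bond, which leaves the aldehyde, the esters and all stereocentres untouched.

Step 11
Reactants: 14 dimethyl 11-oxo-12,13,14,15,16-pentanorlabdane-18,19-dioate
Product: 16 dimethyl 11-oxo-9α-(phenylselanyl)-12,13,14,15,16-pentanorlabdane-18,19-dioate, via silyl enol ether 15 (not isolated)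
Conditions: TMSOTf, Et3N, CH2Cl2, 0 °C; then PhSeCl, −78 °C
Reagents that add atoms: phenylselanyl chloride, Cl[Se]c1ccccc1
Why: α-selenenylation of an aldehyde through its silyl enol ether, in which PhSeCl attacks the C9=C11 enol ether on the α face, opposite the axial C10 and C8 methyl groups, so that selenium ends up cis to H-8 as the syn elimination of step 12 requires.

Step 12
Reactants: 16 dimethyl 11-oxo-9α-(phenylselanyl)-12,13,14,15,16-pentanorlabdane-18,19-dioate
Product: 18 dimethyl 11-oxo-12,13,14,15,16-pentanorlabd-8-ene-18,19-dioate, via selenoxide 17 (not isolated)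
Conditions: H2O2 (30%), pyridine, CH2Cl2, 0 °C → rt
Reagents that add atoms: none
Why: selenoxide elimination, the syn elimination running towards H-8, the only β-hydrogen, to give the tetrasubstituted C8=C9 enal and erase the C8 and C9 stereocentres.

Step 13
Reactants: 18 dimethyl 11-oxo-12,13,14,15,16-pentanorlabd-8-ene-18,19-dioate
Product: 19 dimethyl 11-hydroxy-12,13,14,15,16-pentanorlabd-8-ene-18,19-dioate
Conditions: NaBH4, CeCl3·7H2O, MeOH, 0 °C
Reagents that add atoms: none
Why: Luche 1,2-reduction of the hindered enal, the neopentyl malonate esters being inert to NaBH4 at 0 °C.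

Step 14
Reactants: 19 dimethyl 11-hydroxy-12,13,14,15,16-pentanorlabd-8-ene-18,19-dioate
Product: 20 methyl 11-hydroxy-12,13,14,15,16,18-hexanorlabd-8-en-19-oate (mixture of C4 epimers)
Conditions: LiCl, H2O, DMSO, 160 °C
Reagents that add atoms: none
Why: Krapcho dealkoxycarbonylation, in which chloride demethylates one ester by SN2 at the methyl group, the carboxylate loses CO2 and the enolate is protonated, the C4 configuration being of no consequence because it is reset in step 15.

Step 15
Reactants: 20 methyl 11-hydroxy-12,13,14,15,16,18-hexanorlabd-8-en-19-oate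
Product: 22 methyl 11-hydroxy-12,13,14,15,16-pentanorlabd-8-en-19-oate (4α-methyl, 4β-CO2Me), via dilithium alkoxide enolate 21 (not isolated)
Conditions: LiN(i-Pr)2 (2.5 equiv), THF, −78 → 0 °C; MeI (1.3 equiv), −78 → −20 °C; then H2O
Reagents that add atoms: iodomethane, CI
Why: ester enolate alkylation within the alkoxide–enolate dianion, in which MeI approaches C4 from the equatorial α face because the β face is blocked by the syn-axial C10 methyl, setting C4 with methyl α and ester β, while the lithium alkoxide is not methylated at low temperature.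

Step 16
Reactants: 22 methyl 11-hydroxy-12,13,14,15,16-pentanorlabd-8-en-19-oate
Product: 23 methyl 11-bromo-12,13,14,15,16-pentanorlabd-8-en-19-oate
Conditions: CBr4, PPh3, CH2Cl2, 0 °C
Reagents that add atoms: tetrabromomethane, BrC(Br)(Br)Br
Why: Appel bromination of the primary allylic alcohol under neutral conditions, by SN2 at C11 without allylic transposition because C8 is fully substituted.

Step 17
Reactants: 24 (E)-4-chloro-3-methylbut-2-enyl acetate
Product: 25 (E)-3-methyl-4-(phenylsulfonyl)but-2-enyl acetate
Conditions: PhSO2Na, DMF, rt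
Reagents that add atoms: sodium benzenesulfinate, [Na+].[O-]S(=O)c1ccccc1
Why: SN2 S-alkylation of the sulfinate by the primary allylic chloride with retention of the E alkene.

Step 18
Reactants: 25 (E)-3-methyl-4-(phenylsulfonyl)but-2-enyl acetate
Product: 26 (E)-3-methyl-4-(phenylsulfonyl)but-2-en-1-ol
Conditions: K2CO3 (cat.), MeOH, 0 °C
Reagents that add atoms: none
Why: base-catalysed methanolysis of the acetate at 0 °C, mild enough not to isomerise the allyl sulfone to the vinyl sulfone.

Step 19
Reactants: 26 (E)-3-methyl-4-(phenylsulfonyl)but-2-en-1-ol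
Product: 27 tert-butyldimethyl{[(E)-3-methyl-4-(phenylsulfonyl)but-2-enyl]oxy}silane
Conditions: TBSCl, imidazole, DMF, rt
Reagents that add atoms: tert-butyldimethylsilyl chloride, CC(C)(C)[Si](C)(C)Cl
Why: silylation of the primary alcohol to mask it against n-BuLi in step 20.

Step 20
Reactants: 27 tert-butyldimethyl{[(E)-3-methyl-4-(phenylsulfonyl)but-2-enyl]oxy}silane; 23 methyl 11-bromo-12,13,14,15,16-pentanorlabd-8-en-19-oate
Product: 29 methyl 15-(tert-butyldimethylsilyloxy)-12-(phenylsulfonyl)labda-8,13E-dien-19-oate (C12 epimers), via lithiated sulfone 28 (not isolated)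
Conditions: 27, n-BuLi, THF, −78 °C; then 23, −78 → −20 °C
Reagents that add atoms: none
Why: alkylation of an α-sulfonyl allyl carbanion, which reacts at its α carbon (C12) with the primary allylic bromide by SN2 to form the C11–C12 bond, the E alkene being kept at low temperature and the new C12 centre being removed in step 22.

Step 21
Reactants: 29 methyl 15-(tert-butyldimethylsilyloxy)-12-(phenylsulfonyl)labda-8,13E-dien-19-oate
Product: 30 15-(tert-butyldimethylsilyloxy)-12-(phenylsulfonyl)labda-8,13E-dien-19-oic acid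
Conditions: n-PrSLi, HMPA, rt; then dil. HCl, 0 °C
Reagents that add atoms: none
Why: SN2 demethylation of the hindered axial methyl ester by thiolate at the methyl carbon, which avoids attack at the shielded carbonyl and leaves the sulfone and the silyl ether alone.

Step 22
Reactants: 30 15-(tert-butyldimethylsilyloxy)-12-(phenylsulfonyl)labda-8,13E-dien-19-oic acid
Product: 31 15-(tert-butyldimethylsilyloxy)labda-8,13E-dien-19-oic acid
Conditions: PdCl2(dppp) (5 mol%), LiBHEt3 (4 equiv), THF, 0 °C; then dil. HCl, 0 °C
Reagents that add atoms: none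
Why: palladium-catalysed reductive desulfonylation, in which zerovalent palladium formed in situ ionises the allylic sulfone to an allylpalladium complex and hydride is delivered to C12, the terminus remote from the C15 oxygen, with retention of the 13E geometry, while the acid is masked in situ as its lithium carboxylate, which LiBHEt3 does not reduce.

Step 23
Reactants: 31 15-(tert-butyldimethylsilyloxy)labda-8,13E-dien-19-oic acid
Product: 32 15-hydroxylabda-8,13E-dien-19-oic acid
Conditions: HF·pyridine, pyridine, THF, 0 °C → rt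
Reagents that add atoms: none
Why: fluoride cleavage of the primary silyl ether under buffered conditions that do not touch the acid or the alkenes.

Step 24
Reactants: 32 15-hydroxylabda-8,13E-dien-19-oic acid
Product: 33 15-acetoxylabda-8,13E-dien-19-oic acid (4S,5R,10S; the target)
Conditions: Ac2O, pyridine, DMAP (cat.), CH2Cl2, 0 °C → rt; aqueous work-up
Reagents that add atoms: acetic anhydride, CC(=O)OC(C)=O
Why: DMAP-catalysed acylation of the primary allylic alcohol, the hindered axial carboxylic acid giving at most a mixed anhydride that is hydrolysed on aqueous work-up.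

**Compound list**
1 | dimethyl malonate | COC(=O)CC(=O)OC | starting material
2 | (E)-pent-2-enal | CC/C=C/C=O | starting material
3 | dimethyl 2-[(E)-pent-2-enylidene]malonate | CC/C=C/C=C(C(=O)OC)C(=O)OC | intermediate
4 | geranyl acetate | CC(=O)OC/C=C(\C)CCC=C(C)C | starting material
5 | 6,7-epoxygeranyl acetate (racemic) | CC(=O)OC/C=C(\C)CCC1OC1(C)C | intermediate
6 | (E)-3-methyl-6-oxohex-2-enyl acetate | CC(=O)OC/C=C(\C)CCC=O | intermediate
7 | (E)-6-hydroxy-3-methylhex-2-enyl acetate | CC(=O)OC/C=C(\C)CCCO | intermediate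
8 | (E)-6-iodo-3-methylhex-2-enyl acetate | CC(=O)OC/C=C(\C)CCCI | intermediate
9 | sodium trienolate of 3 (not isolated) | [Na+].COC(=O)[C-](/C=C/C=C/C)C(=O)OC | intermediate
10 | dimethyl 2-[(E)-6-acetoxy-4-methylhex-4-enyl]-2-[(1E,3E)-penta-1,3-dienyl]malonate | C/C=C/C=C/C(C(=O)OC)(C(=O)OC)CCC/C(C)=C/COC(C)=O | intermediate
11 | dimethyl 2-[(E)-6-hydroxy-4-methylhex-4-enyl]-2-[(1E,3E)-penta-1,3-dienyl]malonate | C/C=C/C=C/C(C(=O)OC)(C(=O)OC)CCC/C(C)=C/CO | intermediate
12 | dimethyl 2-[(E)-4-methyl-6-oxohex-4-enyl]-2-[(1E,3E)-penta-1,3-dienyl]malonate | C/C=C/C=C/C(C(=O)OC)(C(=O)OC)CCC/C(C)=C/C=O | intermediate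
13 | dimethyl 11-oxo-12,13,14,15,16-pentanorlabd-6-ene-18,19-dioate (5α-H, 8β-Me, 9β-CHO, 10β-Me) | O=C[C@H]1[C@@H](C)C=C[C@H]2C(C(=O)OC)(C(=O)OC)CCC[C@]12C | intermediate
14 | dimethyl 11-oxo-12,13,14,15,16-pentanorlabdane-18,19-dioate (8β-Me, 9β-CHO) | O=C[C@H]1[C@@H](C)CC[C@H]2C(C(=O)OC)(C(=O)OC)CCC[C@]12C | intermediate
15 | C9=C11 trimethylsilyl enol ether of 14 (not isolated) | C[Si](C)(C)OC=C1[C@@H](C)CC[C@H]2C(C(=O)OC)(C(=O)OC)CCC[C@]12C | intermediate
16 | dimethyl 11-oxo-9α-(phenylselanyl)-12,13,14,15,16-pentanorlabdane-18,19-dioate | O=C[C@@]1([Se]c3ccccc3)[C@@H](C)CC[C@H]2C(C(=O)OC)(C(=O)OC)CCC[C@]12C | intermediate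
17 | selenoxide of 16 (not isolated) | O=C[C@@]1([Se](=O)c3ccccc3)[C@@H](C)CC[C@H]2C(C(=O)OC)(C(=O)OC)CCC[C@]12C | intermediate
18 | dimethyl 11-oxo-12,13,14,15,16-pentanorlabd-8-ene-18,19-dioate | O=CC1=C(C)CC[C@H]2C(C(=O)OC)(C(=O)OC)CCC[C@]12C | intermediate
19 | dimethyl 11-hydroxy-12,13,14,15,16-pentanorlabd-8-ene-18,19-dioate | OCC1=C(C)CC[C@H]2C(C(=O)OC)(C(=O)OC)CCC[C@]12C | intermediate
20 | methyl 11-hydroxy-12,13,14,15,16,18-hexanorlabd-8-en-19-oate (C4 epimers) | OCC1=C(C)CC[C@H]2C(C(=O)OC)CCC[C@]12C | intermediate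
21 | dilithium alkoxide–ester enolate of 20 (not isolated) | [Li+].[Li+].[O-]CC1=C(C)CC[C@H]2C(=C([O-])OC)CCC[C@]12C | intermediate
22 | methyl 11-hydroxy-12,13,14,15,16-pentanorlabd-8-en-19-oate (4α-Me, 4β-CO2Me) | OCC1=C(C)CC[C@H]2[C@@](C)(C(=O)OC)CCC[C@]12C | intermediate
23 | methyl 11-bromo-12,13,14,15,16-pentanorlabd-8-en-19-oate | BrCC1=C(C)CC[C@H]2[C@@](C)(C(=O)OC)CCC[C@]12C | intermediate
24 | (E)-4-chloro-3-methylbut-2-enyl acetate | CC(=O)OC/C=C(\C)CCl | starting material
25 | (E)-3-methyl-4-(phenylsulfonyl)but-2-enyl acetate | CC(=O)OC/C=C(\C)CS(=O)(=O)c1ccccc1 | intermediate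
26 | (E)-3-methyl-4-(phenylsulfonyl)but-2-en-1-ol | OC/C=C(\C)CS(=O)(=O)c1ccccc1 | intermediate
27 | tert-butyldimethyl{[(E)-3-methyl-4-(phenylsulfonyl)but-2-enyl]oxy}silane | CC(C)(C)[Si](C)(C)OC/C=C(\C)CS(=O)(=O)c1ccccc1 | intermediate
28 | α-lithio derivative of 27 (not isolated) | [Li+].CC(C)(C)[Si](C)(C)OC/C=C(\C)[CH-]S(=O)(=O)c1ccccc1 | intermediate
29 | methyl 15-(tert-butyldimethylsilyloxy)-12-(phenylsulfonyl)labda-8,13E-dien-19-oate (C12 epimers) | CC(C)(C)[Si](C)(C)OC/C=C(\C)C(CC1=C(C)CC[C@H]2[C@@](C)(C(=O)OC)CCC[C@]12C)S(=O)(=O)c1ccccc1 | intermediate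
30 | 15-(tert-butyldimethylsilyloxy)-12-(phenylsulfonyl)labda-8,13E-dien-19-oic acid | CC(C)(C)[Si](C)(C)OC/C=C(\C)C(CC1=C(C)CC[C@H]2[C@@](C)(C(=O)O)CCC[C@]12C)S(=O)(=O)c1ccccc1 | intermediate
31 | 15-(tert-butyldimethylsilyloxy)labda-8,13E-dien-19-oic acid | CC(C)(C)[Si](C)(C)OC/C=C(\C)CCC1=C(C)CC[C@H]2[C@@](C)(C(=O)O)CCC[C@]12C | intermediate
32 | 15-hydroxylabda-8,13E-dien-19-oic acid | OC/C=C(\C)CCC1=C(C)CC[C@H]2[C@@](C)(C(=O)O)CCC[C@]12C | intermediate
33 | 15-acetoxylabda-8,13E-dien-19-oic acid (4S,5R,10S) | CC(=O)OC/C=C(\C)CCC1=C(C)CC[C@H]2[C@@](C)(C(=O)O)CCC[C@]12C | target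

**Step count**
Total: 24 steps. Longest linear sequence: 20 steps (from geranyl acetate 4 through steps 2–16 and 20–24).

**Steps most likely to fail**

Step 9. The cycloaddition may stall because the β,β-disubstituted enal is a sluggish dienophile, or the malonate esters may compete for the boron centre and erode turnover and facial discrimination. The fallback is an auxiliary-controlled intramolecular Diels–Alder reaction; it sets out from 12 and comes back at 13. Pinnick oxidation of 12 (NaClO2, NaH2PO4, 2-methylbut-2-ene, t-BuOH/H2O) should give (2E,8E,10E)-7,7-bis(methoxycarbonyl)-3-methyldodeca-2,8,10-trienoic acid F1. Pivaloyl chloride and Et3N convert it into the mixed pivalic anhydride F2, which acylates lithiated (S)-4-benzyloxazolidin-2-one to the trienimide F3. Me2AlCl (1.4 equiv, CH2Cl2, −30 °C) then promotes the cycloaddition through the chelated s-cis acyl oxazolidinone, whose benzyl group leaves the Si face of C9 open, to the trans-fused imide cycloadduct F4. LiBH4/MeOH (THF, 0 °C) removes the auxiliary to give the C11 alcohol F5, and Dess–Martin periodinane oxidises it to 13.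

Step 6. The trienolate may be alkylated at C6 or C8 instead of C4, or the new C7=C8 alkene may form partly with Z geometry, which prevents the s-cis diene conformation needed in step 9. The fallback builds the diene stepwise with defined geometry; it sets out from 1 and 8 and comes back at 10. Sodium dimethyl malonate (NaH, excess 1, THF/DMF) is alkylated by 8 to dimethyl 2-[(E)-6-acetoxy-4-methylhex-4-enyl]malonate F6. DBU-catalysed Michael addition to acrolein gives dimethyl 2-[(E)-6-acetoxy-4-methylhex-4-enyl]-2-(3-oxopropyl)malonate F7. Dehydrogenation with IBX (DMSO, 70 °C) gives dimethyl 2-[(E)-6-acetoxy-4-methylhex-4-enyl]-2-[(E)-3-oxoprop-1-enyl]malonate F8. Takai ethylidenation (CH3CHI2, CrCl2, THF, rt) then forms the C7=C8 bond with E geometry and delivers 10.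

Step 22. Hydride may be delivered to C14 instead of C12, which moves the alkene to C12=C13, or the allylpalladium intermediate may isomerise and lose the 13E geometry. The fallback avoids any sulfone by building the side chain from acetoacetate; it sets out from 23 and comes back at 32. The dianion of methyl acetoacetate (NaH, then n-BuLi, THF, 0 °C) is alkylated by 23 at its terminal carbon to give methyl 13-oxo-19-methoxycarbonyl β-keto ester F9. NaH and ClP(O)(OEt)2 convert it into the (Z)-enol diethyl phosphate F10. Me2CuLi (Et2O, −78 → −45 °C) replaces the phosphate by methyl with retention to give the (E)-enoate diester F11. i-Bu2AlH (2.2 equiv, CH2Cl2, −78 °C) reduces the unhindered conjugated ester in preference to the axial neopentyl C19 ester to give methyl 15-hydroxylabda-8,13E-dien-19-oate F12. n-PrSLi in HMPA then cleaves the C19 methyl ester to give 32.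

**Further compounds**
F1 | step 9 | (2E,8E,10E)-7,7-bis(methoxycarbonyl)-3-methyldodeca-2,8,10-trienoic acid | C/C=C/C=C/C(C(=O)OC)(C(=O)OC)CCC/C(C)=C/C(=O)O
F2 | step 9 | mixed pivalic anhydride of F1 | C/C=C/C=C/C(C(=O)OC)(C(=O)OC)CCC/C(C)=C/C(=O)OC(=O)C(C)(C)C
F3 | step 9 | N-acyl (S)-4-benzyloxazolidin-2-one of F1 (trienimide) | C/C=C/C=C/C(C(=O)OC)(C(=O)OC)CCC/C(C)=C/C(=O)N1[C@@H](Cc2ccccc2)COC1=O
F4 | step 9 | trans-fused imide cycloadduct (5α-H, 8β-Me, 9β-acyl, 10β-Me) | O=C([C@H]1[C@@H](C)C=C[C@H]2C(C(=O)OC)(C(=O)OC)CCC[C@]12C)N1[C@@H](Cc2ccccc2)COC1=O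
F5 | step 9 | dimethyl 11-hydroxy-12,13,14,15,16-pentanorlabd-6-ene-18,19-dioate | OC[C@H]1[C@@H](C)C=C[C@H]2C(C(=O)OC)(C(=O)OC)CCC[C@]12C
F6 | step 6 | dimethyl 2-[(E)-6-acetoxy-4-methylhex-4-enyl]malonate | COC(=O)C(CCC/C(C)=C/COC(C)=O)C(=O)OC
F7 | step 6 | dimethyl 2-[(E)-6-acetoxy-4-methylhex-4-enyl]-2-(3-oxopropyl)malonate | COC(=O)C(CCC=O)(CCC/C(C)=C/COC(C)=O)C(=O)OC
F8 | step 6 | dimethyl 2-[(E)-6-acetoxy-4-methylhex-4-enyl]-2-[(E)-3-oxoprop-1-enyl]malonate | COC(=O)C(/C=C/C=O)(CCC/C(C)=C/COC(C)=O)C(=O)OC
F9 | step 22 | dimethyl 13-oxo-16-norlabd-8-ene-15,19-dioate (β-keto ester) | COC(=O)CC(=O)CCC1=C(C)CC[C@H]2[C@@](C)(C(=O)OC)CCC[C@]12C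
F10 | step 22 | (Z)-enol diethyl phosphate of F9 | COC(=O)/C=C(\OP(=O)(OCC)OCC)CCC1=C(C)CC[C@H]2[C@@](C)(C(=O)OC)CCC[C@]12C
F11 | step 22 | dimethyl labda-8,13E-diene-15,19-dioate | COC(=O)/C=C(\C)CCC1=C(C)CC[C@H]2[C@@](C)(C(=O)OC)CCC[C@]12C
F12 | step 22 | methyl 15-hydroxylabda-8,13E-dien-19-oate | OC/C=C(\C)CCC1=C(C)CC[C@H]2[C@@](C)(C(=O)OC)CCC[C@]12C
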